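**Retrosynthetic overview**

- The target is cut last at the CH2 bridge between C1 of ring A and C3 of ring B (6-ethyl-4-hydroxy-5-methyl-2-pyranone), which leads back to a ring A aldehyde and the free pyranone (reductive alkylation).
- The strategy rests on ring A (C1 CH2, C2 OH, C3 prenyl, C4 OH, C5 (R)-2-methylbutanoyl, C6 OMe). The C4 hydroxyl oxygen and the C5 acyl carbon sit on neighbouring ring carbons, with the C6 methoxy group on the other side of C5. Both bonds (C4–O and C5–C=O) are cut together, back to a C4–C5 aryne and (R)-2-methylbutanoic acid, so the stereocentre is bought.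
- The aryne precursor is the C4 triflate / C5 trimethylsilyl arene, made from a C5 bromide by retro-Brook shift. The C3 prenyl group comes from a Claisen shift of the C4 1,1-dimethylallyl ether, and the C1 formyl group from formylation of 5-methoxyresorcinol.
- Ring order: ring A is present from the start; ring B is closed by lactonisation of a 3,5-dioxo ester made from methyl 3-oxopentanoate; the key step closes no ring.

Key step: step 11

Remark: ring A is numbered in all names as C1 (formyl carbon, later the CH2 bridge), C2 (OH), C3 (prenyl = 3-methylbut-2-enyl), C4 (OH), C5 (acyl), C6 (OMe). (R)-2-Methylbutanoic acid is assumed to be bought in high enantiomeric purity.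

**Route**

Step 1
Reactants: 1 5-methoxyresorcinol
Product: 3 2,4-dihydroxy-6-methoxybenzaldehyde, via aryl iminium chloride 2 (not isolated)
Conditions: POCl3, DMF, MeCN, 0 °C → rt; then H2O, 50 °C
Reagents that add atoms: N,N-dimethylformamide CN(C)C=O; water O
Why: Vilsmeier–Haack formylation, in which the chloroiminium ion should attack the ring carbon para to one hydroxyl and ortho to the other (between OH and OMe) rather than the more crowded carbon between the two hydroxyls, as in the formylation of orcinol, and water then hydrolyses iminium salt 2 to the aldehyde.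

Step 2
Reactants: 3 2,4-dihydroxy-6-methoxybenzaldehyde; 4 2-methylbut-3-yn-2-ol
Product: 6 2-hydroxy-6-methoxy-4-(2-methylbut-3-yn-2-yloxy)benzaldehyde, via 2-methylbut-3-yn-2-yl trifluoroacetate 5 (not isolated)
Conditions: 4, (CF3CO)2O, DBU, MeCN, −5 °C; then 3, CuCl2·2H2O (cat.), DBU, MeCN, −5 → 0 °C
Reagents that add atoms: none
Why: Copper-catalysed propargylic etherification, in which trifluoroacetate 5 ionises through a copper acetylide and is captured by the phenoxide of the C4 hydroxyl (the more acidic one, para to the formyl group), while the C2 hydroxyl stays locked in its hydrogen bond to the formyl oxygen.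

Step 3
Reactants: 6 2-hydroxy-6-methoxy-4-(2-methylbut-3-yn-2-yloxy)benzaldehyde
Product: 7 2-hydroxy-6-methoxy-4-(2-methylbut-3-en-2-yloxy)benzaldehyde
Conditions: H2 (1 atm), Pd/CaCO3 poisoned with Pb(OAc)2 (Lindlar catalyst), quinoline, EtOAc, rt
Reagents that add atoms: none
Why: Lindlar semihydrogenation, which should reduce the terminal alkyne to the vinyl group and stop there, leaving the formyl group and the aryl ether untouched.

Step 4
Reactants: 7 2-hydroxy-6-methoxy-4-(2-methylbut-3-en-2-yloxy)benzaldehyde
Product: 9 2,4-dihydroxy-6-methoxy-3-(3-methylbut-2-enyl)benzaldehyde, via C3 cyclohexadienone 8 (not isolated)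
Conditions: PhNEt2, 130 °C
Reagents that add atoms: none
Why: Aromatic Claisen rearrangement ([3,3]-sigmatropic shift), in which the tertiary allyl ether transposes to a linear prenyl group on an ortho carbon; C3 should be preferred over C5 because the hydrogen bond between the C2 hydroxyl and the formyl group fixes double-bond character in the C3–C4 bond, and dienone 8 then enolises in the basic solvent, which also keeps the new ortho-prenyl phenol from closing to a chroman.

Step 5
Reactants: 9 2,4-dihydroxy-6-methoxy-3-(3-methylbut-2-enyl)benzaldehyde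
Product: 10 5-bromo-2,4-dihydroxy-6-methoxy-3-(3-methylbut-2-enyl)benzaldehyde
Conditions: NBS (1.0 equiv), iPr2NH (0.1 equiv), CH2Cl2, −78 → −20 °C
Reagents that add atoms: N-bromosuccinimide O=C1CCC(=O)N1Br
Why: Electrophilic aromatic bromination at C5, the only ring carbon still bearing hydrogen and one activated by all three oxygens; the N-bromoamine formed from NBS and the catalytic amine is delivered ortho to the free C4 hydroxyl and should react there at low temperature faster than it opens the prenyl double bond.

Step 6
Reactants: 10 5-bromo-2,4-dihydroxy-6-methoxy-3-(3-methylbut-2-enyl)benzaldehyde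
Product: 11 4-acetoxy-5-bromo-2-hydroxy-6-methoxy-3-(3-methylbut-2-enyl)benzaldehyde
Conditions: Ac2O (1.05 equiv), Et3N, CH2Cl2, 0 °C
Reagents that add atoms: acetic anhydride CC(=O)OC(C)=O
Why: Selective O-acetylation, in which the C4 hydroxyl (made more acidic by the ortho bromine and the para formyl group) takes the single equivalent of anhydride while the chelated C2 hydroxyl stays free, so that the two phenols are told apart.

Step 7
Reactants: 11 4-acetoxy-5-bromo-2-hydroxy-6-methoxy-3-(3-methylbut-2-enyl)benzaldehyde
Product: 12 4-acetoxy-5-bromo-6-methoxy-2-(methoxymethoxy)-3-(3-methylbut-2-enyl)benzaldehyde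
Conditions: MOMCl, iPr2NEt, CH2Cl2, 0 → 40 °C
Reagents that add atoms: chloromethyl methyl ether COCCl
Why: Williamson-type O-alkylation with the reactive chloromethyl ether under amine base, which should protect the remaining chelated C2 hydroxyl as its MOM ether without touching the aryl acetate.

Step 8
Reactants: 12 4-acetoxy-5-bromo-6-methoxy-2-(methoxymethoxy)-3-(3-methylbut-2-enyl)benzaldehyde
Product: 13 2-[4-acetoxy-5-bromo-6-methoxy-2-(methoxymethoxy)-3-(3-methylbut-2-enyl)phenyl]-1,3-dioxolane
Conditions: TMSOCH2CH2OTMS, TMSOTf (cat.), CH2Cl2, −78 → −20 °C; pyridine quench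
Reagents that add atoms: 1,2-bis(trimethylsilyloxy)ethane C[Si](C)(C)OCCO[Si](C)(C)C
Why: Aprotic acetalisation catalysed by TMSOTf with the bis-silyl ether of ethylene glycol, driven by formation of hexamethyldisiloxane; without protic acid the MOM ether, the acetate and the prenyl group should survive, and the formyl group becomes inert to organolithium reagents.

Step 9
Reactants: 13 2-[4-acetoxy-5-bromo-6-methoxy-2-(methoxymethoxy)-3-(3-methylbut-2-enyl)phenyl]-1,3-dioxolane
Product: 14 2-[5-bromo-4-hydroxy-6-methoxy-2-(methoxymethoxy)-3-(3-methylbut-2-enyl)phenyl]-1,3-dioxolane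
Conditions: K2CO3, MeOH, 0 °C; pH 7 buffer work-up, crude product taken on
Reagents that add atoms: none
Why: Base-catalysed methanolysis (transesterification) of the aryl acetate, which frees the C4 hydroxyl while the dioxolane and the MOM ether are stable to carbonate.

Step 10
Reactants: 14 2-[5-bromo-4-hydroxy-6-methoxy-2-(methoxymethoxy)-3-(3-methylbut-2-enyl)phenyl]-1,3-dioxolane
Product: 17 2-[6-methoxy-2-(methoxymethoxy)-3-(3-methylbut-2-enyl)-4-(trifluoromethylsulfonyloxy)-5-(trimethylsilyl)phenyl]-1,3-dioxolane, via C4 trimethylsilyl ether 15 (not isolated), via lithium C5-silyl phenoxide 16 (not isolated)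
Conditions: HMDS, THF, 65 °C, then evaporation; n-BuLi, THF, −78 °C; Tf2O, −78 °C; aq NaHCO3
Reagents that add atoms: hexamethyldisilazane C[Si](C)(C)N[Si](C)(C)C; trifluoromethanesulfonic anhydride O=S(=O)(OS(=O)(=O)C(F)(F)F)C(F)(F)F
Why: Retro-Brook route to an ortho-silylaryl triflate, in which silylation of the C4 hydroxyl, bromine–lithium exchange at C5 (faster than any deprotonation) and 1,3-migration of silicon from oxygen to the C5 carbanion give lithium phenoxide 16, which is triflated in the same flask; the dioxolane and the MOM ether tolerate n-BuLi at −78 °C.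

Step 11
Reactants: 17 2-[6-methoxy-2-(methoxymethoxy)-3-(3-methylbut-2-enyl)-4-(trifluoromethylsulfonyloxy)-5-(trimethylsilyl)phenyl]-1,3-dioxolane; 18 (R)-2-methylbutanoic acid
Product: 22 2-[4-hydroxy-6-methoxy-2-(methoxymethoxy)-5-((2R)-2-methylbutanoyl)-3-(3-methylbut-2-enyl)phenyl]-1,3-dioxolane, via cesium carboxylate 19 (not isolated), via C4–C5 aryne 20 (not isolated), via C5 aryl cesium ester 21 (not isolated)
Conditions: 18 (3 equiv), Cs2CO3 (1.5 equiv), MeOH, rt, then evaporation and toluene azeotrope; 17 (1 equiv), CsF (3 equiv), 18-crown-6 (3 equiv), THF, 50 °C; aq NH4Cl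
Reagents that add atoms: none
Why: Fluoride attacks the C5 silicon of 17 and triflate leaves from C4 to give aryne 20; the carboxylate oxygen of 19 adds to C4, and the C5 aryl anion of 21 attacks its own ester carbonyl through a four-membered transition state that opens to the C5 ketone and the C4 phenoxide (an anionic Fries-type 1,3 O→C acyl shift). The closest known reaction is the fluoride-induced insertion of arynes into the C–O bond of carboxylic acids to give ortho-hydroxyaryl ketones, applied here to a fully substituted aryne. The step closes no ring and sets no stereocentre: the R centre arrives in acid 18 and should be kept, because the acyl group travels as an intact ester without passing through an enolate, ketene or acylium ion, and the product rests as a cesium 2-acylphenoxide that resists further deprotonation at 50 °C. The step needs oxygen at C4 and acyl at C5, and this should follow from the C6 methoxy group, whose inductive pull polarises the aryne so that the nucleophile enters at the distal carbon and the negative charge develops next to the methoxy group. Acyl transfer is favoured over simple O-arylation by using the dried cesium carboxylate in THF, so that no proton source intercepts aryl anion 21, and the excess of carboxylate should outrun the hindered product phenoxide and any ene reaction of the prenyl group.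

Step 12
Reactants: 22 2-[4-hydroxy-6-methoxy-2-(methoxymethoxy)-5-((2R)-2-methylbutanoyl)-3-(3-methylbut-2-enyl)phenyl]-1,3-dioxolane
Product: 23 2,4-dihydroxy-6-methoxy-5-((2R)-2-methylbutanoyl)-3-(3-methylbut-2-enyl)benzaldehyde
Conditions: HCl (1 M aq), THF/MeOH, 0 °C → rt
Reagents that add atoms: water O
Why: Acid hydrolysis of the two acetals, in which the dioxolane of the electron-rich ring opens first and the MOM ether, now ortho to the free formyl group, follows under the same dilute acid, which at room temperature should neither cyclise the prenyl phenol to a chroman nor enolise the α-branched ketone.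

Step 13
Reactants: 24 methyl 3-oxopentanoate; 25 N-methoxy-N-methylpropanamide
Product: 27 methyl 4-methyl-3,5-dioxoheptanoate, via dilithium dianion 26 (not isolated)
Conditions: LiN(iPr)2 (2.2 equiv), THF, −78 → 0 °C; 25, −78 → 0 °C; aq NH4Cl
Reagents that add atoms: none
Why: Acylation of a β-keto ester dianion, in which the more reactive γ-carbanion (C4) of 26 adds to the Weinreb amide and the chelated tetrahedral adduct holds until work-up, so that one propanoyl group is introduced; the new C4 centre is not controlled and becomes planar in the next step.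

Step 14
Reactants: 27 methyl 4-methyl-3,5-dioxoheptanoate
Product: 28 6-ethyl-4-hydroxy-5-methyl-2H-pyran-2-one
Conditions: DBU, toluene, 110 °C
Reagents that add atoms: none
Why: Lactonisation (intramolecular transesterification), in which the enol oxygen of the C5 ketone attacks the methyl ester and closes ring B by 6-exo-trig acyl substitution, giving the 4-hydroxy-2-pyranone after loss of methanol.

Step 15
Reactants: 23 2,4-dihydroxy-6-methoxy-5-((2R)-2-methylbutanoyl)-3-(3-methylbut-2-enyl)benzaldehyde; 28 6-ethyl-4-hydroxy-5-methyl-2H-pyran-2-one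
Product: 30 6-ethyl-4-hydroxy-3-{[2,4-dihydroxy-6-methoxy-5-((2R)-2-methylbutanoyl)-3-(3-methylbut-2-enyl)phenyl]methyl}-5-methyl-2H-pyran-2-one (CNP0233274.1), via Knoevenagel alkylidene 29 (not isolated)
Conditions: diethyl 2,6-dimethyl-1,4-dihydropyridine-3,5-dicarboxylate (Hantzsch ester, 1.2 equiv), L-proline (cat.), EtOH, rt → 40 °C
Reagents that add atoms: none
Why: Organocatalytic reductive alkylation (Knoevenagel condensation followed by conjugate transfer hydrogenation), in which proline condenses the formyl group of 23 with C3 of pyranone 28 to alkylidene 29 and the Hantzsch ester reduces it at the benzylic carbon before a second pyranone can add, forming the C1–CH2–C3 bridge without touching the prenyl group or the stereocentre.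

**Compound list**

1 | 5-methoxyresorcinol (5-methoxybenzene-1,3-diol) | COc1cc(O)cc(O)c1 | starting material
2 | (2,4-dihydroxy-6-methoxybenzylidene)dimethyliminium chloride | C[N+](C)=Cc1c(O)cc(O)cc1OC.[Cl-] | intermediate
3 | 2,4-dihydroxy-6-methoxybenzaldehyde | O=Cc1c(O)cc(O)cc1OC | intermediate
4 | 2-methylbut-3-yn-2-ol | CC(C)(O)C#C | starting material
5 | 2-methylbut-3-yn-2-yl trifluoroacetate | CC(C)(OC(=O)C(F)(F)F)C#C | intermediate
6 | 2-hydroxy-6-methoxy-4-(2-methylbut-3-yn-2-yloxy)benzaldehyde | O=Cc1c(O)cc(OC(C)(C)C#C)cc1OC | intermediate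
7 | 2-hydroxy-6-methoxy-4-(2-methylbut-3-en-2-yloxy)benzaldehyde | O=Cc1c(O)cc(OC(C)(C)C=C)cc1OC | intermediate
8 | 2-hydroxy-6-methoxy-3-(3-methylbut-2-enyl)-4-oxocyclohexa-1,5-diene-1-carbaldehyde (Claisen dienone, C3 configuration not defined) | O=CC1=C(O)C(CC=C(C)C)C(=O)C=C1OC | intermediate
9 | 2,4-dihydroxy-6-methoxy-3-(3-methylbut-2-enyl)benzaldehyde | O=Cc1c(O)c(CC=C(C)C)c(O)cc1OC | intermediate
10 | 5-bromo-2,4-dihydroxy-6-methoxy-3-(3-methylbut-2-enyl)benzaldehyde | O=Cc1c(O)c(CC=C(C)C)c(O)c(Br)c1OC | intermediate
11 | 4-acetoxy-5-bromo-2-hydroxy-6-methoxy-3-(3-methylbut-2-enyl)benzaldehyde | O=Cc1c(O)c(CC=C(C)C)c(OC(C)=O)c(Br)c1OC | intermediate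
12 | 4-acetoxy-5-bromo-6-methoxy-2-(methoxymethoxy)-3-(3-methylbut-2-enyl)benzaldehyde | O=Cc1c(OCOC)c(CC=C(C)C)c(OC(C)=O)c(Br)c1OC | intermediate
13 | 2-[4-acetoxy-5-bromo-6-methoxy-2-(methoxymethoxy)-3-(3-methylbut-2-enyl)phenyl]-1,3-dioxolane | COCOc1c(CC=C(C)C)c(OC(C)=O)c(Br)c(OC)c1C1OCCO1 | intermediate
14 | 2-[5-bromo-4-hydroxy-6-methoxy-2-(methoxymethoxy)-3-(3-methylbut-2-enyl)phenyl]-1,3-dioxolane | COCOc1c(CC=C(C)C)c(O)c(Br)c(OC)c1C1OCCO1 | intermediate
15 | C4 trimethylsilyl ether of 14 | COCOc1c(CC=C(C)C)c(O[Si](C)(C)C)c(Br)c(OC)c1C1OCCO1 | intermediate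
16 | lithium C4 phenoxide carrying the C5 trimethylsilyl group | [Li+].COCOc1c(CC=C(C)C)c([O-])c([Si](C)(C)C)c(OC)c1C1OCCO1 | intermediate
17 | ring A silyl triflate: 2-[6-methoxy-2-(methoxymethoxy)-3-(3-methylbut-2-enyl)-4-(trifluoromethylsulfonyloxy)-5-(trimethylsilyl)phenyl]-1,3-dioxolane | COCOc1c(CC=C(C)C)c(OS(=O)(=O)C(F)(F)F)c([Si](C)(C)C)c(OC)c1C1OCCO1 | intermediate
18 | (R)-2-methylbutanoic acid | OC(=O)[C@H](C)CC | starting material
19 | cesium (R)-2-methylbutanoate | [Cs+].[O-]C(=O)[C@H](C)CC | intermediate
20 | ring A C4–C5 aryne (C1 dioxolane, C2 OMOM, C3 prenyl, C6 OMe) | COCOC1=C(CC=C(C)C)C#CC(OC)=C1C1OCCO1 | intermediate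
21 | C5 aryl cesium carrying the C4 (R)-2-methylbutanoate ester | [Cs+].COCOc1c(CC=C(C)C)c(OC(=O)[C@H](C)CC)[c-]c(OC)c1C1OCCO1 | intermediate
22 | 2-[4-hydroxy-6-methoxy-2-(methoxymethoxy)-5-((2R)-2-methylbutanoyl)-3-(3-methylbut-2-enyl)phenyl]-1,3-dioxolane | COCOc1c(CC=C(C)C)c(O)c(C(=O)[C@H](C)CC)c(OC)c1C1OCCO1 | intermediate
23 | 2,4-dihydroxy-6-methoxy-5-((2R)-2-methylbutanoyl)-3-(3-methylbut-2-enyl)benzaldehyde | O=Cc1c(O)c(CC=C(C)C)c(O)c(C(=O)[C@H](C)CC)c1OC | intermediate
24 | methyl 3-oxopentanoate | CCC(=O)CC(=O)OC | starting material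
25 | N-methoxy-N-methylpropanamide | CCC(=O)N(C)OC | starting material
26 | dilithium 2,4-dianion of methyl 3-oxopentanoate | [Li+].[Li+].C[CH-]C(=O)[CH-]C(=O)OC | intermediate
27 | methyl 4-methyl-3,5-dioxoheptanoate (C4 configuration not defined) | CCC(=O)C(C)C(=O)CC(=O)OC | intermediate
28 | 6-ethyl-4-hydroxy-5-methyl-2H-pyran-2-one (ring B) | CCc1oc(=O)cc(O)c1C | intermediate
29 | 3-arylidene-6-ethyl-5-methylpyran-2,4-dione from 23 and 28 (double-bond geometry not defined) | CCC1=C(C)C(=O)C(=Cc2c(O)c(CC=C(C)C)c(O)c(C(=O)[C@H](C)CC)c2OC)C(=O)O1 | intermediate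
30 | 6-ethyl-4-hydroxy-3-{[2,4-dihydroxy-6-methoxy-5-((2R)-2-methylbutanoyl)-3-(3-methylbut-2-enyl)phenyl]methyl}-5-methyl-2H-pyran-2-one | CCc1oc(=O)c(Cc2c(O)c(CC=C(C)C)c(O)c(C(=O)[C@H](C)CC)c2OC)c(O)c1C | target

**Step count and risks**

Total step count: 15 (steps 1–12 for ring A, steps 13–14 for ring B, step 15 for the coupling).
Longest linear sequence: 13 steps (steps 1–12, then step 15).

Steps most likely to fail:

1. Step 11. The C5 aryl anion may be protonated before it reaches the ester carbonyl, so that only O-arylation takes place; the carboxylate may enter at C5 on the crowded aryne; or long exposure to fluoride may erode the α-stereocentre. The fallback makes the same C4–O / C5–acyl pair without an aryne, by an anionic Fries rearrangement triggered by halogen–metal exchange. It sets out from phenol 14, which is esterified with acid 18 (EDC·HCl, cat. 4-(dimethylamino)pyridine, CH2Cl2, 0 °C) to the C4 (R)-2-methylbutanoate of the C5 bromide F1. Treatment with t-BuLi (2 equiv, THF, −100 °C) exchanges the C5 bromine, the aryllithium takes the acyl group from the neighbouring oxygen, and work-up should give 22, where the route is rejoined; steps 10 and 11 are then not needed.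

2. Step 5. The bromine electrophile may add to the prenyl double bond, with the neighbouring hydroxyl closing onto the bromonium ion (bromoetherification), in competition with ring substitution. The fallback uses no electrophilic halogen and replaces bromination and retro-Brook shift by carbamate-directed ortho-metalation. It sets out from 9:
   - iPrNCO with cat. Et3N (CH2Cl2, rt) should carbamoylate only the non-chelated C4 hydroxyl, giving the C4 N-isopropylcarbamate F2.
   - MOMCl/iPr2NEt gives the C2 MOM ether F3.
   - Acetalisation as in step 8 gives the dioxolane F4.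
   - N-Silylation (TMSOTf, TMEDA, Et2O, 0 °C), then n-BuLi/TMEDA at −78 °C, lithiates C5 (the only ring C–H, flanked by carbamate and methoxy), and TMSCl gives the C5 trimethylsilyl carbamate F5.
   - DBU and Et2NH in MeCN at 40 °C cleave the carbamate to the phenoxide, the isocyanate being taken up by the amine, and PhNTf2 triflates it to 17, where the route is rejoined.

3. Step 15. The hindered, hydrogen-bonded and electron-rich formyl group may condense slowly, and alkylidene 29 may be trapped by a second pyranone or by the C2 hydroxyl before hydride transfer. The fallback reverses the order of reduction and C–C bond formation (quinone methide alkylation). It sets out from 23: NaBH4 (THF/MeOH, −20 °C) should reduce only the formyl group, not the chelated and hindered ketone, to the benzylic alcohol F6. Warming crude F6 with pyranone 28 in aqueous 1,4-dioxane (60–80 °C) expels water to an ortho-quinone methide, which is captured at C3 of 28 in a Michael addition to give target 30.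

Further compounds
F1 | step 11 | 2-[5-bromo-6-methoxy-2-(methoxymethoxy)-4-((2R)-2-methylbutanoyloxy)-3-(3-methylbut-2-enyl)phenyl]-1,3-dioxolane | COCOc1c(CC=C(C)C)c(OC(=O)[C@H](C)CC)c(Br)c(OC)c1C1OCCO1
F2 | step 5 | 2-hydroxy-6-methoxy-3-(3-methylbut-2-enyl)-4-(propan-2-ylcarbamoyloxy)benzaldehyde | CC(C)NC(=O)Oc1cc(OC)c(C=O)c(O)c1CC=C(C)C
F3 | step 5 | 6-methoxy-2-(methoxymethoxy)-3-(3-methylbut-2-enyl)-4-(propan-2-ylcarbamoyloxy)benzaldehyde | CC(C)NC(=O)Oc1cc(OC)c(C=O)c(OCOC)c1CC=C(C)C
F4 | step 5 | 2-[6-methoxy-2-(methoxymethoxy)-3-(3-methylbut-2-enyl)-4-(propan-2-ylcarbamoyloxy)phenyl]-1,3-dioxolane | CC(C)NC(=O)Oc1cc(OC)c(C2OCCO2)c(OCOC)c1CC=C(C)C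
F5 | step 5 | 2-[6-methoxy-2-(methoxymethoxy)-3-(3-methylbut-2-enyl)-4-(propan-2-ylcarbamoyloxy)-5-(trimethylsilyl)phenyl]-1,3-dioxolane | CC(C)NC(=O)Oc1c([Si](C)(C)C)c(OC)c(C2OCCO2)c(OCOC)c1CC=C(C)C
F6 | step 15 | (2R)-1-[2,4-dihydroxy-3-(hydroxymethyl)-6-methoxy-5-(3-methylbut-2-enyl)phenyl]-2-methylbutan-1-one | OCc1c(O)c(CC=C(C)C)c(O)c(C(=O)[C@H](C)CC)c1OC
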